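Its constants were drawn at random within sensible limits.

- Work in percent of the starting material charged, and watch the pair target and isomer of the product: their equilibrium ratio, isomer of the product over target at the hot temperature, is the quantity to carry, Q.

| setting | Saturday's | Wednesday's | Sunday's | Friday's |
|---|---|---|---|---|
| starting material | 1.5 M | 1.5 M | 1.5 M | 1.5 M |
| protic impurity | 1.50 M | 1.50 M | 1.50 M | 1.50 M |
| time | 10 d | 10 d | 10 d | 10 d |
| remark | at 60 °C until 5.0 d, from then on at 20 °C |  |  |  |
| temperature |  | 60 °C | 40 °C | 20 °C |

- the best flask by amount of target, in percent of the starting material charged; "all alike" if 1.5 percentage points covers them all (Saturday's / Wednesday's / Sunday's / Friday's / all alike)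
- amount of target at the end, in percent of the starting material charged, Saturday's
- amount of target at the end, in percent of the starting material charged, Wednesday's
- amount of target at the end, in percent of the starting material charged, Sunday's
- amount of target at the end, in percent of the starting material charged, Friday's

- at 20 °C the constants are as listed, elsewhere as the activation energies and enthalpies make them

    starting material ⇌ intermediate (K1 = 0.51, k1 = 0.20 /h, Ea1 = 98.0 kJ/mol, ΔH1 = −14.0 kJ/mol)
    intermediate → target (k2 = 0.051 /h, Ea2 = 98.0 kJ/mol)
    target ⇌ isomer of the product (K3 = 0.57, k3 = 8.4 × 10⁻⁴ /h, Ea3 = 111 kJ/mol, ΔH3 = 18.0 kJ/mol)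
    starting material + protic impurity → quenched substrate (k4 = 0.011 /M/h, Ea4 = 81.0 kJ/mol)
    (constants at 20 °C)

- Find first the concentration that sets the order of the loss: the quench is second order, but protic impurity is charged at 1.50 M, so treat its rate constant times that concentration as a pseudo-first-order constant on the starting material.
- At 20 °C, the intermediate returns to starting material at 0.392 /h, faster than it goes on to target at 0.051 /h, so take the step from starting material to intermediate as a pre-equilibrium, and assume the same form when hot.
- Define g, the kept share, as the rate constant to target times the equilibrium constant of the first step, over that product plus the pseudo-first-order constant: g = 61.2% at 20 °C and 64.6% at 60 °C; protic impurity is consumed, so read both as low estimates.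
- Solve the first extreme, the isomerisation frozen: target equals g.
- Solve the second extreme, the isomerisation at equilibrium: target equals g/(1+Q), with Q = 1.38 at 60 °C and 0.914 at 40 °C.
- Place each flask by the relaxation half-life of the pair. Wednesday's has 0.0842 d, short against 10 d, so it sits at the second extreme: 27.1%.
- Sunday's has 0.895 d, shorter than 10 d, so it sits there too; with g = 63.0% at 40 °C, this gives 32.9%.
- Friday's has 12.5 d, longer than 10 d, so it lies between 39.0% and 61.2%; relaxing from the frozen extreme gives 51.7%.
- Saturday's reaches the hot equilibrium, then relaxes toward the cold one with that same half-life for 5.00 d, which gives 30.5%.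
- Expect this order: Friday's on top.
- Set beside this the forecast: 32% for Saturday's, 28.5% for Wednesday's, 34.5% for Sunday's, 54% for Friday's, with the remark “Friday's therefore keeps by far the most target”.
- Read the simulation: 31.9% for Saturday's, 28.3% for Wednesday's, 34.4% for Sunday's and 54.9% for Friday's, which ends highest.
- Carry Q to a repeat of Wednesday's at 45 °C: shift it from 60 °C with the enthalpy of the isomerisation to 1.02, and reckon the kept share at that temperature, 63.5%, which gives target at 31.4%. That flask ends with target at 32.8% and isomer of the product at 33.4%.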